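**Retrosynthetic overview**

1. The target is an ether-linked dimer of one monomer. Cutting the C4–O bond of unit A (3R,4S, trans) from O6 of unit B (3R,4R, cis) by a Mitsunobu inversion traces both halves to one cis-(3R,4R)-4-hydroxy-3-methylisochromanone skeleton.
2. That cis alcohol comes from a racemic 3-methylisochromane-1,4-dione by asymmetric transfer hydrogenation with dynamic kinetic resolution, used once for each half.
3. Enabling feature: in the lactone ring (C1, O2, C3, C4, C4a, C8a), C3 is bound to the ring oxygen O2 and carries only H and CH3, and its neighbour C4 is an oxygen-bearing benzylic carbon on C4a, ortho to the carboxyl-bearing C8a. The dione is therefore an isomer of a vinyl ester (O2–C3H=CH2) beside an aryl aldehyde (C4), and C3–C4 is made by adding the formyl C–H across the vinyl group.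
4. The aldehyde–vinyl ester comes from methyl 4-O-methylgallate. Its two free ring positions are equivalent, so ortho-lithiation and trapping with vinyl chloroformate installs C1, O2 and C3 in one step.
5. Ring order: the benzene ring is bought, the lactone ring is closed once (step 7), and the same ring serves as unit A (after reduction) and unit B (reduced after coupling).

Key step: step 7

Assumption: methyl 3,5-dihydroxy-4-methoxybenzoate and vinyl chloroformate are taken as commercial; isochromanone numbering (C1 carbonyl, O2, C3, C4, C4a, C5–C8, C8a) is used for both halves, unit A being the half whose C4 carries the aryl ether and unit B the half with the free 4-OH.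

**Route**

Step 1
Reactants: 1 methyl 3,5-dihydroxy-4-methoxybenzoate
Product: 2 methyl 4-methoxy-3,5-bis(methoxymethoxy)benzoate
Conditions: MOMCl (2.5 equiv), i-Pr2NEt (3 equiv), CH2Cl2, 0 °C to rt
Reagents that add atoms: chloromethyl methyl ether, COCCl
Why: Williamson-type O-alkylation of the two equivalent phenols should give the bis(MOM) ether, which tolerates the hydride, organolithium, rhodium and ruthenium steps and later directs the ortho-lithiation.

Step 2
Reactants: 2 methyl 4-methoxy-3,5-bis(methoxymethoxy)benzoate
Product: 3 [4-methoxy-3,5-bis(methoxymethoxy)phenyl]methanol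
Conditions: LiAlH4, THF, 0 °C
Reagents that add atoms: none
Why: Hydride reduction of the methyl ester to the benzylic alcohol, with the MOM acetals inert to LiAlH4.

Step 3
Reactants: 3 [4-methoxy-3,5-bis(methoxymethoxy)phenyl]methanol
Product: 4 4-methoxy-3,5-bis(methoxymethoxy)benzaldehyde
Conditions: MnO2 (10 equiv), CH2Cl2, rt
Reagents that add atoms: none
Why: Activated MnO2 oxidises benzylic alcohols selectively and stops at the aldehyde.

Step 4
Reactants: 4 4-methoxy-3,5-bis(methoxymethoxy)benzaldehyde
Product: 5 5-(dimethoxymethyl)-2-methoxy-1,3-bis(methoxymethoxy)benzene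
Conditions: HC(OMe)3 (3 equiv), PPTS (5 mol %), MeOH, rt
Reagents that add atoms: trimethyl orthoformate, COC(OC)OC; methanol, CO
Why: Acid-catalysed acetalisation driven by the orthoformate masks the aldehyde against the organolithium and makes it a second ortho-directing group, while PPTS at rt is too weak to cleave aryl MOM ethers.

Step 5
Reactants: 5 5-(dimethoxymethyl)-2-methoxy-1,3-bis(methoxymethoxy)benzene
Product: 7 ethenyl 2-(dimethoxymethyl)-5-methoxy-4,6-bis(methoxymethoxy)benzoate, via aryllithium 6 (not isolated)
Conditions: s-BuLi (1.15 equiv), TMEDA, THF, −78 °C; then cannulated into ClCO2CH=CH2 (3 equiv), THF, −78 °C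
Reagents that add atoms: vinyl chloroformate, C=COC(=O)Cl
Why: Directed ortho-metalation is unambiguous because the two remaining ring hydrogens are equivalent and each lies between an OMOM and the acetal, and inverse addition of the hindered aryllithium to excess chloroformate should give the vinyl ester by acyl substitution (chloride leaves, not vinyloxide) without a second addition.

Step 6
Reactants: 7 ethenyl 2-(dimethoxymethyl)-5-methoxy-4,6-bis(methoxymethoxy)benzoate
Product: 8 ethenyl 2-formyl-5-methoxy-4,6-bis(methoxymethoxy)benzoate
Conditions: PPTS (10 mol %), acetone/H2O 10:1, rt; used directly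
Reagents that add atoms: water, O
Why: Mild acid hydrolysis of an aryl dimethyl acetal should be far faster than cleavage of the phenolic MOM ethers or hydrolysis of the vinyl ester.

Step 7
Reactants: 8 ethenyl 2-formyl-5-methoxy-4,6-bis(methoxymethoxy)benzoate
Product: 9 rac-7-methoxy-6,8-bis(methoxymethoxy)-3-methylisochromane-1,4-dione
Conditions: [Rh(cod)Cl]2 (2.5 mol %), rac-BINAP (5.5 mol %), AgBF4 (5 mol %), ClCH2CH2Cl (0.05 M), 60 °C
Reagents that add atoms: none
Why: Proposed new method: a cationic bisphosphine complex of monovalent rhodium should add oxidatively into the formyl C–H bond, the resulting acyl hydride of trivalent rhodium is held in a six-membered chelate by the neighbouring ester carbonyl oxygen, the vinyl C=C inserts into Rh–H with hydrogen going to the terminal CH2 and rhodium to the oxygen-bearing carbon, and C–C reductive elimination from the seven-membered acyl–alkyl rhodacycle forms the C3–C4 bond, the C3 methyl group and the C4 ketone in one atom-economic isomerisation. The closest known reactions are the rhodium-catalysed intramolecular olefin hydroacylations that give six-membered benzo-fused ketones from 2-allylbenzaldehydes and the branched-selective hydroformylation of vinyl acetate, which shows the same Markovnikov Rh–H insertion into an enol ester; an enol ester has not served as the olefin of an intramolecular hydroacylation, hence the label. The one ring closed is the lactone ring (C1, O2, C3, C4, C4a, C8a), in the 6-exo-trig mode at the internal vinyl carbon. The new stereocentre C3 is formed without control on purpose (racemic ligand), because it lies between the C4 ketone and O2, epimerises through the enol and is fixed together with C4 in step 8. The step needs branched over linear insertion and hydroacylation over decarbonylation: the first is secured by the polarised enol ester and by the six- versus seven-membered ring alternative, the second by intramolecularity and by the carbonyl chelation that fills the vacant site needed for CO extrusion.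

Step 8
Reactants: 9 rac-7-methoxy-6,8-bis(methoxymethoxy)-3-methylisochromane-1,4-dione
Product: 10 (3R,4R)-4-hydroxy-7-methoxy-6,8-bis(methoxymethoxy)-3-methylisochroman-1-one
Conditions: RuCl[(S,S)-TsDPEN](p-cymene) (2 mol %), HCO2H/Et3N 5:2, CH2Cl2, 30 °C
Reagents that add atoms: none
Why: Noyori asymmetric transfer hydrogenation with dynamic kinetic resolution: C3–H racemises quickly in the amine buffer, the (S,S) catalyst should deliver hydride to the aryl-ketone face that gives 4R (same spatial sense as (S)-1-tetralol, descriptor R because C3 outranks the aryl carbon) and anti to the C3 methyl, so only the 3R ketone is reduced and the cis (3R,4R) alcohol results.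

Step 9
Reactants: 9 rac-7-methoxy-6,8-bis(methoxymethoxy)-3-methylisochromane-1,4-dione
Product: 11 rac-6,8-dihydroxy-7-methoxy-3-methylisochromane-1,4-dione
Conditions: TFA/CH2Cl2 1:5, H2O (5 equiv), 0 °C to rt
Reagents that add atoms: none
Why: Acid hydrolysis of the two aryl MOM acetals on a dione that has no benzylic alcohol and no fixed stereocentre to lose.

Step 10
Reactants: 10 (3R,4R)-4-hydroxy-7-methoxy-6,8-bis(methoxymethoxy)-3-methylisochroman-1-one; 11 rac-6,8-dihydroxy-7-methoxy-3-methylisochromane-1,4-dione (1.3 equiv)
Product: 12 (3R,4S)-4-[(8-hydroxy-7-methoxy-3-methyl-1,4-dioxoisochroman-6-yl)oxy]-7-methoxy-6,8-bis(methoxymethoxy)-3-methylisochroman-1-one (both C3 epimers of the dione half)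
Conditions: PPh3 (1.5 equiv), DIAD (1.5 equiv), THF, 0 °C to rt
Reagents that add atoms: none
Why: Mitsunobu etherification: the alcohol, activated in situ by PPh3/DIAD, should be displaced in SN2 fashion by the 6-OH phenol (para to the lactone carbonyl, the most acidic and least hindered OH; the 8-OH is chelated to C1=O), inverting C4 from R to S and giving the trans ether of unit A.

Step 11
Reactants: 12 (3R,4S)-4-[(8-hydroxy-7-methoxy-3-methyl-1,4-dioxoisochroman-6-yl)oxy]-7-methoxy-6,8-bis(methoxymethoxy)-3-methylisochroman-1-one
Product: 13 (3R,4S)-4-{[(3R,4R)-4,8-dihydroxy-7-methoxy-3-methyl-1-oxoisochroman-6-yl]oxy}-7-methoxy-6,8-bis(methoxymethoxy)-3-methylisochroman-1-one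
Conditions: RuCl[(S,S)-TsDPEN](p-cymene) (3 mol %), HCO2H/Et3N 5:2, CH2Cl2, 30 °C
Reagents that add atoms: none
Why: The same Noyori transfer hydrogenation with dynamic kinetic resolution should funnel both C3 epimers of the dione half into the cis (3R,4R) alcohol of unit B under catalyst control, the stereocentres of unit A being non-enolisable.

Step 12
Reactants: 13 (3R,4S)-4-{[(3R,4R)-4,8-dihydroxy-7-methoxy-3-methyl-1-oxoisochroman-6-yl]oxy}-7-methoxy-6,8-bis(methoxymethoxy)-3-methylisochroman-1-one
Product: 14 (3R,4S)-4-{[(3R,4R)-4,8-dihydroxy-7-methoxy-3-methyl-1-oxoisochroman-6-yl]oxy}-6,8-dihydroxy-7-methoxy-3-methylisochroman-1-one (CNP0139537.4)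
Conditions: TFA/CH2Cl2 1:9, H2O (5 equiv), 0 °C; pH 7 buffer work-up
Reagents that add atoms: none
Why: Acidic MOM cleavage, in which the benzylic C4–O bonds should resist ionisation (ortho lactone carbonyl, 7-OMe twisted out of conjugation by two flanking oxygens) and the absence of base avoids acyl migration of the free 4-OH onto C1.

**Compound list**

1 | methyl 3,5-dihydroxy-4-methoxybenzoate | COc1c(O)cc(C(=O)OC)cc1O | starting material
2 | methyl 4-methoxy-3,5-bis(methoxymethoxy)benzoate | COc1c(OCOC)cc(C(=O)OC)cc1OCOC | intermediate
3 | [4-methoxy-3,5-bis(methoxymethoxy)phenyl]methanol | COc1c(OCOC)cc(CO)cc1OCOC | intermediate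
4 | 4-methoxy-3,5-bis(methoxymethoxy)benzaldehyde | COc1c(OCOC)cc(C=O)cc1OCOC | intermediate
5 | 5-(dimethoxymethyl)-2-methoxy-1,3-bis(methoxymethoxy)benzene | COc1c(OCOC)cc(C(OC)OC)cc1OCOC | intermediate
6 | [2-(dimethoxymethyl)-5-methoxy-4,6-bis(methoxymethoxy)phenyl]lithium | COc1c(OCOC)cc(C(OC)OC)c([Li])c1OCOC | intermediate
7 | ethenyl 2-(dimethoxymethyl)-5-methoxy-4,6-bis(methoxymethoxy)benzoate | COc1c(OCOC)cc(C(OC)OC)c(c1OCOC)C(=O)OC=C | intermediate
8 | ethenyl 2-formyl-5-methoxy-4,6-bis(methoxymethoxy)benzoate | COc1c(OCOC)cc(C=O)c(c1OCOC)C(=O)OC=C | intermediate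
9 | rac-7-methoxy-6,8-bis(methoxymethoxy)-3-methylisochromane-1,4-dione | COc1c(OCOC)cc2c(c1OCOC)C(=O)OC(C)C2=O | intermediate
10 | (3R,4R)-4-hydroxy-7-methoxy-6,8-bis(methoxymethoxy)-3-methylisochroman-1-one | COc1c(OCOC)cc2c(c1OCOC)C(=O)O[C@H](C)[C@@H]2O | intermediate
11 | rac-6,8-dihydroxy-7-methoxy-3-methylisochromane-1,4-dione | COc1c(O)cc2c(c1O)C(=O)OC(C)C2=O | intermediate
12 | (3R,4S)-4-[(8-hydroxy-7-methoxy-3-methyl-1,4-dioxoisochroman-6-yl)oxy]-7-methoxy-6,8-bis(methoxymethoxy)-3-methylisochroman-1-one | COc1c(OCOC)cc2c(c1OCOC)C(=O)O[C@H](C)[C@H]2Oc1cc2c(c(O)c1OC)C(=O)OC(C)C2=O | intermediate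
13 | (3R,4S)-4-{[(3R,4R)-4,8-dihydroxy-7-methoxy-3-methyl-1-oxoisochroman-6-yl]oxy}-7-methoxy-6,8-bis(methoxymethoxy)-3-methylisochroman-1-one | COc1c(OCOC)cc2c(c1OCOC)C(=O)O[C@H](C)[C@H]2Oc1cc2c(c(O)c1OC)C(=O)O[C@H](C)[C@@H]2O | intermediate
14 | (3R,4S)-4-{[(3R,4R)-4,8-dihydroxy-7-methoxy-3-methyl-1-oxoisochroman-6-yl]oxy}-6,8-dihydroxy-7-methoxy-3-methylisochroman-1-one | COc1c(O)cc2c(c1O)C(=O)O[C@H](C)[C@H]2Oc1cc2c(c(O)c1OC)C(=O)O[C@H](C)[C@@H]2O | target

**Step count and risks**

Total step count: 12. Longest linear sequence: 11 (steps 1–8, 10, 11, 12); step 9 is a one-step branch from 9.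

Steps most likely to fail:

1. Step 7. Decarbonylation of the acyl rhodium hydride, or insertion of rhodium into the vinyl ester C–O bond, may outrun olefin insertion. The fallback sets out from 8 and comes back at 9, with the polarity of the C3–C4 bond formation reversed. With Fe(acac)3 (20 mol %) and PhSiH3 in EtOH/ethylene glycol at 40 °C, hydrogen-atom transfer to the terminal vinyl carbon should give the α-acyloxy radical at C3. This radical adds 6-exo to the aldehyde carbon, the iron-catalysed reductive radical cyclisation known for alkene-tethered carbonyl compounds. The product should be racemic 4-hydroxy-7-methoxy-6,8-bis(methoxymethoxy)-3-methylisochroman-1-one F1 as a cis/trans mixture. Oxidation of F1 without delay with Dess–Martin periodinane (NaHCO3, CH2Cl2, 0 °C) should give 9.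

2. Step 10. β-Elimination of the activated alcohol toward the isocoumarin, or sluggish displacement at the hindered secondary benzylic carbon with partial ionisation and erosion of the inversion, may lower the yield of trans ether. The fallback sets out from 10 (with 11) and comes back at 12, replacing inversion by substrate-controlled SN1 substitution. Cl3CCN with catalytic DBU in CH2Cl2 at −20 °C (short contact, to avoid acyl migration of the alkoxide) should give (3R,4R)-7-methoxy-6,8-bis(methoxymethoxy)-3-methyl-1-oxoisochroman-4-yl 2,2,2-trichloroacetimidate F4. Treatment of F4 with 11 and catalytic TMSOTf in CH2Cl2 at −40 °C should ionise C4, and the phenol should add anti to the C3 methyl group to give the trans ether 12 whatever the imidate configuration.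

3. Step 8. Reduction may outpace C3 epimerisation, facial control may be incomplete (trans or enantiomeric alcohol), or the new 4-OH may migrate onto C1 in the amine buffer. The fallback sets out from 9 and comes back at 10, using diastereoselective reduction and enzymatic resolution in place of the dynamic kinetic resolution. NaBH4 with CeCl3·7H2O in MeOH at −78 °C (hydride anti to the methyl) should give the racemic cis alcohol, that is 10 together with its enantiomer (3S,4S)-4-hydroxy-7-methoxy-6,8-bis(methoxymethoxy)-3-methylisochroman-1-one F2. Immobilised Candida antarctica lipase B with vinyl acetate in MTBE should, by the usual enantiopreference of lipases for cyclic benzylic alcohols, acetylate F2 to (3S,4S)-7-methoxy-6,8-bis(methoxymethoxy)-3-methyl-1-oxoisochroman-4-yl acetate F3. Unreacted 10 is then separated by chromatography.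

**Further compounds**

F1 | step 7 | rac-4-hydroxy-7-methoxy-6,8-bis(methoxymethoxy)-3-methylisochroman-1-one (cis/trans mixture) | COc1c(OCOC)cc2c(c1OCOC)C(=O)OC(C)C2O
F2 | step 8 | (3S,4S)-4-hydroxy-7-methoxy-6,8-bis(methoxymethoxy)-3-methylisochroman-1-one | COc1c(OCOC)cc2c(c1OCOC)C(=O)O[C@@H](C)[C@H]2O
F3 | step 8 | (3S,4S)-7-methoxy-6,8-bis(methoxymethoxy)-3-methyl-1-oxoisochroman-4-yl acetate | COc1c(OCOC)cc2c(c1OCOC)C(=O)O[C@@H](C)[C@H]2OC(C)=O
F4 | step 10 | (3R,4R)-7-methoxy-6,8-bis(methoxymethoxy)-3-methyl-1-oxoisochroman-4-yl 2,2,2-trichloroacetimidate | COc1c(OCOC)cc2c(c1OCOC)C(=O)O[C@H](C)[C@@H]2OC(=N)C(Cl)(Cl)Cl
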